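Raised to the ketone level at C3 (3-dehydroquinate), the cyclohexane shows two aldol-type ring bonds to one carbonyl. C2 and C4 flank C3, and C1 (tertiary α-hydroxy ester) and C5 (secondary carbinol) are its two β-carbons. The route rests on cutting C1–C2 and C4–C5. The key step joins a C2–C3–C4 donor, the N-Cbz enamine of benzyloxyacetone, to a C1–C6–C5 acceptor, a γ-benzyloxy-β,γ-unsaturated α-keto ester. One Cu(II)–bis(oxazoline)-catalysed double aza-ene [3+3] annulation closes the ring and sets C5, C4 and C1. Both precursors are flat, achiral, one-step compounds. The C3 ketone later gives the axial carbinol that stays free.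

Key step: step 3

Assumption: quinic acid numbering is used (C1 carries the carboxyl group, C3 the free carbinol, C4 and C5 the esters). The sense of induction of the Cu–box complex is extrapolated from additions to Cu-bound α-keto esters, and the (S,S)-ligand would be used if it proved opposite.

Step 1
Reactants: 1 benzyl vinyl ether; 2 tert-butyl chlorooxoacetate (tert-butyl oxalyl chloride)
Product: 3 tert-butyl (E)-4-(benzyloxy)-2-oxobut-3-enoate
Conditions: pyridine (1.2 equiv), CH2Cl2, 0 °C to rt
Reagents that add atoms: none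
Why: Acylation of an enol ether by an oxalyl half-ester chloride (addition, then loss of HCl) is the standard entry to 4-alkoxy-2-oxobut-3-enoates and should give the conjugated E alkene.

Step 2
Reactants: 4 1-(benzyloxy)propan-2-one; 5 benzyl carbamate
Product: 6 benzyl N-[(E)-1-(benzyloxy)prop-1-en-2-yl]carbamate (benzyloxy group trans to nitrogen)
Conditions: TsOH·H2O (5 mol %), toluene, reflux, Dean–Stark; E isomer separated on Et3N-deactivated SiO2
Reagents that add atoms: none
Why: Acid-catalysed condensation of a ketone with a carbamate (standard enecarbamate synthesis) should dehydrate toward the oxygen-bearing carbon to the more substituted alkene; the E and Z isomers are separable and the Z isomer can be re-equilibrated with the same acid.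

Step 3
Reactants: 3 tert-butyl (E)-4-(benzyloxy)-2-oxobut-3-enoate; 6 benzyl N-[(E)-1-(benzyloxy)prop-1-en-2-yl]carbamate
Product: 10 tert-butyl 4,5-di-O-benzyl-3-dehydroquinate, via open-chain N-Cbz ketimine 7 (not isolated), via terminal enecarbamate 8 (not isolated), via cyclic N-Cbz ketimine 9 (not isolated)
Conditions: [Cu((R,R)-t-Bu-box)](OTf)2 (10 mol %), 4 Å MS, CH2Cl2, −40 °C to rt; then 1 M HCl, THF, 0 °C
Reagents that add atoms: water, O
Why: Proposed new method: the s-cis 1-oxadiene of 3, held flat by O,O-chelation to Cu(II), is attacked at C5 by the CH terminus (C4) of 6 through an endo, hetero-Diels–Alder-like conjugate aza-ene transition state in which the carbamate N–H is passed on to C6, so ketimine 7 and a still Cu-bound C1 ketone arise without a free enolate; 7 tautomerises to the less hindered enecarbamate 8, whose CH2 (C2) adds to C1 in a second aza-ene step to give 9, and dilute acid then hydrolyses the C=N bond to 10. The closest known reaction types are Cu–bis(oxazoline)-catalysed inverse-electron-demand hetero-Diels–Alder reactions of γ-alkoxy-β,γ-unsaturated α-keto esters with enol ethers and N-vinyl carbamates, Cu-catalysed aza-ene additions of enecarbamates to glyoxylates and alkylidene malonates, and the amine-catalysed Michael–aldol [3+3] annulation of ketones with such keto esters. The single new ring closes in a 6-(enolendo)-exo-trig mode through a chair. C5 is controlled by the ligand, which leaves one face of the chelate open; C4 follows from the E geometry of 6 and the endo position of nitrogen, which put its benzyloxy group exo and hence trans to O5; C1 is controlled by the same open face (Re at the ketone) and, in the same sense, by the chair with O4, O5 and the ester equatorial and the new oxygen axial. The step needs 1,4- before 1,2-attack on 3, which the donor-deactivated ketone and the chelated s-cis diene secure, and attack through C4 rather than C3 of 6, which the unsubstituted CH terminus and the tertiary N-acyliminium ion secure. The N-acyl group is essential, since a free amine catalyst would displace the benzyloxy group of 3, and the internal proton shuttle avoids the base that would eliminate O5.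

Step 4
Reactants: 10 tert-butyl 4,5-di-O-benzyl-3-dehydroquinate
Product: 11 tert-butyl 4,5-di-O-benzylquinate (natural quinic acid configuration at C1, C3, C4, C5)
Conditions: L-Selectride (2.2 equiv), THF, −78 °C; then H2O
Reagents that add atoms: none
Why: Diastereoselective ketone reduction with a bulky trialkylborohydride should come from the equatorial side of C3, away from the axial C1 oxygen (which consumes the first equivalent), and give the axial (3R) alcohol cis to O1 and O4.

Step 5
Reactants: 11 tert-butyl 4,5-di-O-benzylquinate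
Product: 12 tert-butyl 4,5-di-O-benzyl-3-O-(triethylsilyl)quinate
Conditions: TESCl (1.3 equiv), imidazole, DMF, 0 °C to rt
Reagents that add atoms: chlorotriethylsilane, CC[Si](Cl)(CC)CC
Why: Silyl ether formation should take the secondary C3–OH, while the tertiary C1–OH next to the ester stays free.

Step 6
Reactants: 12 tert-butyl 4,5-di-O-benzyl-3-O-(triethylsilyl)quinate
Product: 13 tert-butyl 3-O-(triethylsilyl)quinate (free 4,5-diol and C1–OH)
Conditions: H2 (1 atm), 10% Pd/C, EtOAc, rt
Reagents that add atoms: none
Why: Hydrogenolysis of both benzyl ethers is done before any cinnamoyl alkene is present, and in an aprotic solvent the TES ether and the tert-butyl ester should persist.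

Step 7
Reactants: 14 4-tert-butoxybenzaldehyde; 15 malonic acid
Product: 16 (E)-3-(4-tert-butoxyphenyl)prop-2-enoic acid
Conditions: pyridine, piperidine (cat.), 90 °C
Reagents that add atoms: none
Why: Knoevenagel–Doebner condensation with decarboxylation should give the E cinnamic acid, and the aryl tert-butyl ether is inert to amine bases.

Step 8
Reactants: 13 tert-butyl 3-O-(triethylsilyl)quinate; 16 (E)-3-(4-tert-butoxyphenyl)prop-2-enoic acid (2.5 equiv)
Product: 17 tert-butyl 4,5-bis-O-[(E)-4-tert-butoxycinnamoyl]-3-O-(triethylsilyl)quinate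
Conditions: DCC (2.6 equiv), DMAP (0.4 equiv), CH2Cl2, 0 °C to rt
Reagents that add atoms: none
Why: Steglich esterification should acylate the two equatorial secondary hydroxyl groups, while O3 is silylated and the tertiary C1–OH is too hindered.

Step 9
Reactants: 17 tert-butyl 4,5-bis-O-[(E)-4-tert-butoxycinnamoyl]-3-O-(triethylsilyl)quinate
Product: 18 target
Conditions: TFA–CH2Cl2–H2O (10:10:1), 0 °C to rt
Reagents that add atoms: none
Why: Acidolysis should remove the tert-butyl ester, both aryl tert-butyl ethers and the TES ether in one operation, and it leaves the cinnamate esters and all stereocentres untouched under non-basic conditions that disfavour acyl migration.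

Compound list
1 | benzyl vinyl ether | C=COCc1ccccc1 | starting material
2 | tert-butyl chlorooxoacetate | CC(C)(C)OC(=O)C(=O)Cl | starting material
3 | tert-butyl (E)-4-(benzyloxy)-2-oxobut-3-enoate | CC(C)(C)OC(=O)C(=O)/C=C/OCc1ccccc1 | intermediate
4 | 1-(benzyloxy)propan-2-one | CC(=O)COCc1ccccc1 | starting material
5 | benzyl carbamate | NC(=O)OCc1ccccc1 | starting material
6 | benzyl N-[(E)-1-(benzyloxy)prop-1-en-2-yl]carbamate | C/C(NC(=O)OCc1ccccc1)=C\OCc2ccccc2 | intermediate
7 | tert-butyl (4R,5R)-4,5-bis(benzyloxy)-6-{[(benzyloxy)carbonyl]imino}-2-oxoheptanoate | C(c1ccccc1)O[C@@H]([C@H](OCc2ccccc2)CC(=O)C(=O)OC(C)(C)C)C(C)=NC(=O)OCc3ccccc3 | intermediate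
8 | tert-butyl (4R,5R)-4,5-bis(benzyloxy)-6-{[(benzyloxy)carbonyl]amino}-2-oxohept-6-enoate | C(c1ccccc1)O[C@@H]([C@H](OCc2ccccc2)CC(=O)C(=O)OC(C)(C)C)C(=C)NC(=O)OCc3ccccc3 | intermediate
9 | N-Cbz ketimine of 10 (C3=N–Cbz, same configuration at C1, C4, C5) | C(c1ccccc1)O[C@@H]2C(=NC(=O)OCc4ccccc4)C[C@@](O)(C(=O)OC(C)(C)C)C[C@H]2OCc3ccccc3 | intermediate
10 | tert-butyl 4,5-di-O-benzyl-3-dehydroquinate, i.e. tert-butyl (1R,3R,4S)-3,4-bis(benzyloxy)-1-hydroxy-5-oxocyclohexane-1-carboxylate | C(c1ccccc1)O[C@@H]2C(=O)C[C@@](O)(C(=O)OC(C)(C)C)C[C@H]2OCc3ccccc3 | intermediate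
11 | tert-butyl 4,5-di-O-benzylquinate | C(c1ccccc1)O[C@@H]2[C@H](O)C[C@@](O)(C(=O)OC(C)(C)C)C[C@H]2OCc3ccccc3 | intermediate
12 | tert-butyl 4,5-di-O-benzyl-3-O-(triethylsilyl)quinate | C(c1ccccc1)O[C@@H]2[C@H](O[Si](CC)(CC)CC)C[C@@](O)(C(=O)OC(C)(C)C)C[C@H]2OCc3ccccc3 | intermediate
13 | tert-butyl 3-O-(triethylsilyl)quinate | O[C@@H]1[C@H](O[Si](CC)(CC)CC)C[C@@](O)(C(=O)OC(C)(C)C)C[C@H]1O | intermediate
14 | 4-tert-butoxybenzaldehyde | CC(C)(C)Oc1ccc(C=O)cc1 | starting material
15 | malonic acid | OC(=O)CC(=O)O | starting material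
16 | (E)-3-(4-tert-butoxyphenyl)prop-2-enoic acid | CC(C)(C)Oc1ccc(/C=C/C(=O)O)cc1 | intermediate
17 | tert-butyl 4,5-bis-O-[(E)-4-tert-butoxycinnamoyl]-3-O-(triethylsilyl)quinate | CC(C)(C)Oc1ccc(/C=C/C(=O)O[C@@H]2[C@H](O[Si](CC)(CC)CC)C[C@@](O)(C(=O)OC(C)(C)C)C[C@H]2OC(=O)/C=C/c3ccc(OC(C)(C)C)cc3)cc1 | intermediate
18 | target | O=C(/C=C/c1ccc(O)cc1)O[C@@H]1[C@H](O)C[C@@](O)(C(=O)O)C[C@H]1OC(=O)/C=C/c1ccc(O)cc1 | target

Total step count: 9. Longest linear sequence: 7 (step 1 or 2, then steps 3, 4, 5, 6, 8, 9).

Steps most likely to fail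

Step 3. The first adduct may rest as a closed N,O-aminal instead of opening. Imine–enecarbamate drift toward C4 may scramble C4 or expel benzyl alcohol. The enecarbamate may also attack through its substituted carbon.
- The fallback sets out from 3 and 6 and replaces the cascade by three separate known reactions.
- The Cu–box reaction is run at −78 °C and stopped at the endo hetero-Diels–Alder adduct, tert-butyl (2S,3S,4R)-3,4-bis(benzyloxy)-2-{[(benzyloxy)carbonyl]amino}-2-methyl-3,4-dihydro-2H-pyran-6-carboxylate F1, which is isolated.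
- Aqueous oxalic acid in THF hydrolyses it to tert-butyl (4R,5S)-4,5-bis(benzyloxy)-2,6-dioxoheptanoate F2.
- The C1–C2 bond is then closed by amine-catalysed 6-enolendo aldolisation (pyrrolidine–thiourea, benzoic acid), the second half of the known ketone/keto-ester annulation.
- The route is rejoined at 10.

Step 2. Dehydration may run toward the methyl group, and the E and Z isomers may interconvert during purification.
- The fallback sets out from 4 and reaches an N-acyl enamine by reduction instead of condensation.
- Hydroxylamine converts 4 into 1-(benzyloxy)propan-2-one oxime F3.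
- Reductive acylation (Fe powder, Ac2O, AcOH, toluene, 70 °C), a known route from ketoximes to enamides, gives after separation N-[(E)-1-(benzyloxy)prop-1-en-2-yl]acetamide F4.
- F4 takes the place of 6 under the conditions of step 3.
- It passes through the open-chain N-acetyl ketimine F5, the terminal enamide F6 and the cyclic N-acetyl ketimine F7 before hydrolysis.
- The route is rejoined at 10.

Step 9. The three tert-butyl cations may alkylate the freed phenol rings, and prolonged acid may move the C4 acyl group to O3.
- The fallback sets out from 13 and changes the phenol protection.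
- Steglich esterification with commercial (E)-4-acetoxycinnamic acid gives tert-butyl 4,5-bis-O-[(E)-4-acetoxycinnamoyl]-3-O-(triethylsilyl)quinate F8.
- Brief TFA–CH2Cl2–H2O then has to remove only one tert-butyl group and the TES ether while the rings are deactivated, giving 4,5-bis-O-[(E)-4-acetoxycinnamoyl]quinic acid F9.
- The phenolic acetates are cleaved by mild acid hydrolysis (1 M HCl, THF, rt).
- The route is rejoined at 18.

Further compounds
F1 | step 3 | tert-butyl (2S,3S,4R)-3,4-bis(benzyloxy)-2-{[(benzyloxy)carbonyl]amino}-2-methyl-3,4-dihydro-2H-pyran-6-carboxylate | C[C@]1(NC(=O)OCc2ccccc2)OC(C(=O)OC(C)(C)C)=C[C@@H](OCc3ccccc3)[C@@H]1OCc4ccccc4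
F2 | step 3 | tert-butyl (4R,5S)-4,5-bis(benzyloxy)-2,6-dioxoheptanoate | C(c1ccccc1)O[C@@H]([C@H](OCc2ccccc2)CC(=O)C(=O)OC(C)(C)C)C(C)=O
F3 | step 2 | 1-(benzyloxy)propan-2-one oxime | CC(COCc1ccccc1)=NO
F4 | step 2 | N-[(E)-1-(benzyloxy)prop-1-en-2-yl]acetamide | C/C(NC(C)=O)=C\OCc1ccccc1
F5 | step 2 | tert-butyl (4R,5R)-6-(acetylimino)-4,5-bis(benzyloxy)-2-oxoheptanoate | C(c1ccccc1)O[C@@H]([C@H](OCc2ccccc2)CC(=O)C(=O)OC(C)(C)C)C(C)=NC(C)=O
F6 | step 2 | tert-butyl (4R,5R)-6-acetamido-4,5-bis(benzyloxy)-2-oxohept-6-enoate | C(c1ccccc1)O[C@@H]([C@H](OCc2ccccc2)CC(=O)C(=O)OC(C)(C)C)C(=C)NC(C)=O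
F7 | step 2 | N-acetyl ketimine of 10 (C3=N–Ac, same configuration at C1, C4, C5) | C(c1ccccc1)O[C@@H]2C(=NC(C)=O)C[C@@](O)(C(=O)OC(C)(C)C)C[C@H]2OCc3ccccc3
F8 | step 9 | tert-butyl 4,5-bis-O-[(E)-4-acetoxycinnamoyl]-3-O-(triethylsilyl)quinate | CC(=O)Oc1ccc(/C=C/C(=O)O[C@@H]2[C@H](O[Si](CC)(CC)CC)C[C@@](O)(C(=O)OC(C)(C)C)C[C@H]2OC(=O)/C=C/c3ccc(OC(C)=O)cc3)cc1
F9 | step 9 | 4,5-bis-O-[(E)-4-acetoxycinnamoyl]quinic acid | CC(=O)Oc1ccc(/C=C/C(=O)O[C@@H]2[C@H](O)C[C@@](O)(C(=O)O)C[C@H]2OC(=O)/C=C/c3ccc(OC(C)=O)cc3)cc1
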